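Unit labels used throughout: unit 1 = outer fisetinidol (its C4 bound to C6 of unit 2); unit 2 = inner fisetinidol (its C4 bound to C6 of unit 3); unit 3 = catechin; unit 4 = fisetinidol bound through C4 to C8 of unit 3. α/β are used in the usual flavan sense; the C2 aryl of every unit is α.

Assumptions (remarks on the chemistry): the sense of induction of the Pd/t-BuPyOx conjugate addition is carried over from β-substituted cyclic enones, which points to the (R)-ligand for 2S-flavanones; if chromones read the ligand the other way, the (S)-ligand is used and nothing else changes. Compounds 1, 3, 5 and 10 are taken as purchasable.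

## The problem

The target 23 is a branched profisetinidin tetraflavanoid. A (2R,3S)-catechin (unit 3) with a fully substituted ring A carries C4 of one fisetinidol (unit 4) at C8 and C4 of a second (unit 2) at C6, and C6 of unit 2 carries C4 of a third (unit 1). Three C(sp3)–C(aryl) interflavan bonds must therefore be made, each at one defined position of a ring that offers two (C6 against C8 in units 2 and 3), while the equally nucleophilic rings A of units 1 and 4 stay untouched. Of the eleven stereocentres, C2 and C3 of unit 3 come with catechin and are too remote to steer anything. The other nine form three identical all-trans triads: C2 (aryl α), C3 (OH β) and C4 (aryl α). Within a triad only C2 can be set on a small flat precursor, and it lies next to C3 and close to C4, so it can control both. The enabling feature is that in ring C of units 1, 2 and 4 the atoms O3 and H4 lie on the same face, opposite to the C2 aryl, which is the imprint of a syn addition of H and OH across a C3=C4 double bond from the face away from that aryl; because these rings have no oxygen at C5 and C4 bears only carbon and hydrogen, C4 can first be the carbonyl carbon of a flavanone that accepts an aryl anion. The free catechol and phloroglucinol rings are sensitive to air and base, the O1–C2 benzylic ethers open through ring B quinone methides in base, and the electron-rich interflavan bonds suffer in strong acid; the phenols therefore stay benzylated until a last neutral step.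

## Retrosynthesis

23 ⇒ 22. The fourteen O–benzyl bonds are cut (nine phenolic ethers of units 1, 2 and 4, four of unit 3, and O3 of unit 3). One protecting group throughout means one neutral hydrogenolysis at the end and no free phenol before it. The three O3–H groups of units 1, 2 and 4 are born free in the key step and need no protection. The forward reaction must cleave benzyl ethers without touching the C2–O1 or interflavan benzylic bonds.

22 ⇒ 20 (through 21). In each of units 1, 2 and 4 the C3–O bond and the C4–H bond are cut, leaving three C3=C4 double bonds. This removes six of the eleven stereocentres and all three secondary alcohols at once; 20 keeps only the three C2 centres and the two catechin centres. Cutting the C4–aryl bonds here instead (the electrophilic coupling) would leave the C4 configuration to an unbiased cation. The forward reaction must add H and OH syn, with boron at C3, on the face opposite to each C2 aryl, three times in one flask.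

20 ⇒ 17 + two molecules of 4 (through 18 and 19). The bonds C4(unit 1)–C6(unit 2) and C4(unit 4)–C8(unit 3) are cut, and each C3=C4 bond is traced back to a C4 carbinol. Both bonds join the same ketone 4 to an aryl bromide position of 17, so they are made in one double operation. The sites are fixed by the halogens, not by relative nucleophilicity. The forward reaction needs a twofold bromine–lithium exchange, 1,2-addition to an enolisable flavanone without loss of its C2 configuration, and mild dehydration.

17 ⇒ 14 + 9 (through 15 and 16). The bond C4(unit 2)–C6(unit 3) is cut in the same way. The iodide at C6 of 14 is exchanged in the presence of the bromide at C8 of 14 and the bromide at C6 of 9; these two bromides are exactly the handles for the previous disconnection. The precursors are a dihalogenated catechin ether and a monomeric flavanone.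

4 ⇒ 2 + 3 and 9 ⇒ 8 + 3. The C2–C1' bond of each flavanone is cut. This is the only reagent-controlled stereochemical event of the route, and it is carried out on small achiral chromones. A chalcone cyclisation would give racemic material. The forward reaction is a catalytic asymmetric conjugate addition of an arylboronic acid that must tolerate the C6–Br bond of 8.

14 ⇒ 13 ⇒ 12 ⇒ 11 ⇒ 10; 8 ⇒ 6 (through 7) ⇒ 5; 2 ⇒ 1. Only C–halogen and O–benzyl bonds and the pyranone ring of 8 are cut. The halogens of 14 follow the innate order of electrophilic substitution of 5,7-di-O-alkylflavans (C8 first, then the remaining C6), so bromine lands where the later coupling is wanted and iodine where the earlier one is. Ring A of unit 2 is bought with its bromine in place (5).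

## Roads not taken

Alternative 1: the obvious cut is each C4–aryl bond as an electrophilic aromatic substitution: a C4 cation from a protected flavan-3,4-diol such as tri-O-benzylmollisacacidin A1 is captured by ring A of 12 and then of the growing oligomer. The forward key step is a Lewis-acid-mediated Friedel–Crafts alkylation, repeated three times. The chosen plan is better for four reasons. (1) The 5-deoxy cation is attacked on both faces, and the products do not equilibrate, so 4α/4β mixtures are fixed three times. (2) The third bond must go to C6 of unit 2 although C6 and C8 of unit 4 and C8 of unit 2 are equally activated, which calls for blocking groups and their removal. (3) A1 is itself a nucleophile and self-condenses. (4) A1 needs the C3 and C4 oxygens installed on each monomer first, whereas here C3–O and the C4 configuration arise together at the end.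

Alternative 2: the same C4–aryl cut with the C3 oxygen already in place: an aryllithium such as 15 adds to a protected dihydroflavonol, the (2R,3R)-3-silyloxyflavan-4-one A2, to give the tertiary carbinol A3, and the C4 hydroxyl is removed by ionic hydrogenation. The forward key step is hydride capture of the C4 cation. The hydride would enter mainly anti to the O3 substituent, which puts the aryl group cis to O3 (4β), the wrong triad. A2 also needs extra steps to carry O3 with defined configuration. The chosen plan sends H and O to the same face by mechanism, which is what the 3,4-trans target requires.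

Alternative 3: each ring C of units 1, 2 and 4 is cut at O1–C2 and C3–C4 as a hetero-Diels–Alder adduct. A 2-hydroxybenzhydrol such as A4 would lose water to the ortho-quinone methide A5, which would add an (E)-styrene carrying a C3 oxygen surrogate, for example the alkenylboronate A6. This forward key step would form ring C and three stereocentres at once. The chosen plan is better for three reasons. (1) An enol ether dienophile adds with the opposite regiochemistry (2-alkoxy-3-arylchroman), so an untested boron or silicon surrogate is needed. (2) The absolute configuration would have to be imposed by a catalyst three times on a very stabilised, hindered heterodiene. (3) The 2,4-cis outcome depends on an endo preference that the 2,6-dioxygenated aryl group may overturn. In the chosen plan every selectivity is read from one adjacent centre.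

Key step: step 12

## Steps

Step 1
Reactants: 1 7-hydroxy-4H-chromen-4-one
Product: 2 7-(benzyloxy)-4H-chromen-4-one
Conditions: BnBr, K2CO3, DMF, rt
Reagents that add atoms: benzyl bromide, BrCc1ccccc1
Why: Williamson etherification of the only acidic OH; the mild carbonate base does not open the pyranone ring.

Step 2
Reactants: 2 7-(benzyloxy)-4H-chromen-4-one; 3 [3,4-bis(benzyloxy)phenyl]boronic acid
Product: 4 (2S)-7-(benzyloxy)-2-[3,4-bis(benzyloxy)phenyl]-2,3-dihydro-4H-chromen-4-one
Conditions: Pd(OCOCF3)2 (5 mol %), (R)-t-BuPyOx (6 mol %), NH4PF6 (30 mol %), H2O (5 equiv), ClCH2CH2Cl, 60 °C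
Reagents that add atoms: none
Why: Pd-catalysed asymmetric conjugate addition of an arylboronic acid to a chromone (transmetalation, enantio-determining insertion of C2=C3 into the aryl–palladium bond, protonolysis of the enolate); the tert-butyl group of the ligand selects the enone face and sets C2 as S. The conditions are neutral, so the flavanone does not racemise by ring opening.

Step 3
Reactants: 5 1-(5-bromo-2,4-dihydroxyphenyl)ethan-1-one
Product: 6 1-[4-(benzyloxy)-5-bromo-2-hydroxyphenyl]ethan-1-one
Conditions: BnBr (1.05 equiv), K2CO3, acetone, reflux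
Reagents that add atoms: benzyl bromide, BrCc1ccccc1
Why: Williamson etherification selective for the 4-OH, because the 2-OH is held in a hydrogen bond to the ketone and is far less nucleophilic.

Step 4
Reactants: 6 1-[4-(benzyloxy)-5-bromo-2-hydroxyphenyl]ethan-1-one
Product: 8 7-(benzyloxy)-6-bromo-4H-chromen-4-one, via enaminone 7 (not isolated)
Conditions: Me2NCH(OMe)2, toluene, 100 °C; then conc. HCl, CH2Cl2, 40 °C
Reagents that add atoms: N,N-dimethylformamide dimethyl acetal, COC(OC)N(C)C
Why: Enaminone chromone synthesis: condensation of the methyl ketone with the formamide acetal, then acid-promoted addition of the phenol to the enaminone and loss of dimethylamine closes the pyranone (6-endo addition–elimination).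

Step 5
Reactants: 8 7-(benzyloxy)-6-bromo-4H-chromen-4-one; 3 [3,4-bis(benzyloxy)phenyl]boronic acid
Product: 9 (2S)-7-(benzyloxy)-2-[3,4-bis(benzyloxy)phenyl]-6-bromo-2,3-dihydro-4H-chromen-4-one
Conditions: Pd(OCOCF3)2 (5 mol %), (R)-t-BuPyOx (6 mol %), NH4PF6 (30 mol %), H2O (5 equiv), ClCH2CH2Cl, 60 °C
Reagents that add atoms: none
Why: Same asymmetric conjugate addition as step 2, setting C2 as S; the cycle runs on divalent palladium throughout, so no zerovalent palladium is available to insert into the C6–Br bond.

Step 6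
Reactants: 10 (+)-catechin
Product: 11 5,7,3',4'-tetra-O-benzyl-(+)-catechin
Conditions: BnBr (4.4 equiv), K2CO3, DMF, 0 °C to rt, Ar
Reagents that add atoms: benzyl bromide, BrCc1ccccc1
Why: Williamson etherification of the four phenols only; the carbonate base is too weak to deprotonate the C3 alcohol or to open ring C, so C2 and C3 are untouched.

Step 7
Reactants: 11 5,7,3',4'-tetra-O-benzyl-(+)-catechin
Product: 12 3,5,7,3',4'-penta-O-benzyl-(+)-catechin
Conditions: NaH, BnBr, DMF, 0 °C to rt
Reagents that add atoms: benzyl bromide, BrCc1ccccc1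
Why: Williamson etherification of the secondary alcohol; with all phenols capped, no quinone methide pathway can epimerise C2 under the strong base.

Step 8
Reactants: 12 3,5,7,3',4'-penta-O-benzyl-(+)-catechin
Product: 13 8-bromo-3,5,7,3',4'-penta-O-benzyl-(+)-catechin
Conditions: NBS (1.0 equiv), CH2Cl2, −78 °C to rt
Reagents that add atoms: N-bromosuccinimide, O=C1CCC(=O)N1Br
Why: Electrophilic aromatic bromination; in 5,7-di-O-alkylflavans C8 is the more reactive of the two free ring A positions, and ring B is much less activated.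

Step 9
Reactants: 13 8-bromo-3,5,7,3',4'-penta-O-benzyl-(+)-catechin
Product: 14 8-bromo-6-iodo-3,5,7,3',4'-penta-O-benzyl-(+)-catechin
Conditions: NIS (1.1 equiv), CF3CO2H (cat.), CH2Cl2/MeCN, 0 °C to rt
Reagents that add atoms: N-iodosuccinimide, O=C1CCC(=O)N1I
Why: Electrophilic aromatic iodination at C6, the only free position of the trioxygenated ring A, which remains the most electron-rich ring of 13.

Step 10
Reactants: 14 8-bromo-6-iodo-3,5,7,3',4'-penta-O-benzyl-(+)-catechin; 9 (2S)-7-(benzyloxy)-2-[3,4-bis(benzyloxy)phenyl]-6-bromo-2,3-dihydro-4H-chromen-4-one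
Product: 17 8-bromo-6-[(2S)-7-(benzyloxy)-2-[3,4-bis(benzyloxy)phenyl]-6-bromo-2H-chromen-4-yl]-3,5,7,3',4'-penta-O-benzyl-(+)-catechin, via aryllithium 15 (not isolated), via tertiary carbinol 16 (not isolated)
Conditions: n-BuLi (1.05 equiv), THF, −78 °C; cannulate into 9 + CeCl3 (dried), THF, −78 °C; sat. aq NH4Cl; crude: pyridinium p-toluenesulfonate (10 mol %), CH2Cl2, 0 °C to rt, dark
Reagents that add atoms: none
Why: Iodine–lithium exchange is far faster than bromine–lithium exchange, so only C6 of unit 3 is metalated; 1,2-addition of the aryl-metal to the flavan-4-one (CeCl3 favours carbonyl addition over enolisation, which would open ring C and erase C2) gives carbinol 16 as a mixture at C4. The carbinol ionises readily (cation stabilised by the para O7 and the trialkoxyaryl group) and loses H3 in an E1 dehydration, so both C4 epimers converge on the C3=C4 alkene with C2 untouched.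

Step 11
Reactants: 17 8-bromo-6-[(2S)-7-(benzyloxy)-2-[3,4-bis(benzyloxy)phenyl]-6-bromo-2H-chromen-4-yl]-3,5,7,3',4'-penta-O-benzyl-(+)-catechin; 4 (2S)-7-(benzyloxy)-2-[3,4-bis(benzyloxy)phenyl]-2,3-dihydro-4H-chromen-4-one (2.5 equiv)
Product: 20 tris-flav-3-ene (compound 17 with each Br replaced by a (2S)-7-(benzyloxy)-2-[3,4-bis(benzyloxy)phenyl]-2H-chromen-4-yl group), via dilithio species 18 (not isolated), via bis-carbinol 19 (not isolated)
Conditions: t-BuLi (4.2 equiv), THF, −78 °C; cannulate into 4 + CeCl3 (dried), THF, −78 °C; sat. aq NH4Cl; crude: pyridinium p-toluenesulfonate (10 mol %), CH2Cl2, 0 °C to rt, dark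
Reagents that add atoms: none
Why: Twofold bromine–lithium exchange (at −78 °C faster than any deprotonation of benzyl ethers or of the allylic C2–H), twofold 1,2-addition to the same ketone 4, and twofold E1 dehydration as in step 10. Both new interflavan bonds form where the bromine atoms were, at C6 of unit 2 and C8 of unit 3.

Step 12
Reactants: 20 tris-flav-3-ene
Product: 22 tetradeca-O-benzyl ether of the target with free 3-OH in units 1/2/4, via tris(3-boryl) adduct 21 (not isolated)
Conditions: BH3·THF (excess), THF, 0 °C to rt; then 3 M NaOH, 30% H2O2, 0 °C to rt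
Reagents that add atoms: hydrogen peroxide, OO
Why: Each of the three trisubstituted C3=C4 double bonds undergoes the concerted four-centre syn addition of B–H. Boron goes to C3 and hydrogen to C4, because C4 is the fully substituted, diaryl-bearing end that is both more hindered and better able to carry the partial positive charge of the transition state. At each ring the reagent adds to the face of C3 remote from the neighbouring C2 aryl group, so C2 fixes C3, and the syn addition fixes C4 relative to C3: O3 and H4 end up cis, and the C4 aryl is trans to O3 and cis to the C2 aryl, which is the all-trans triad of units 1, 2 and 4. The three events are independent, each read from its own C2, and the remote centres of unit 3 play no part. Alkaline H2O2 then converts each C–B bond into C–O with retention. The closest known reaction type is the hydroboration–oxidation of flav-3-enes and other 2H-chromenes to 2,3-trans-chroman-3-ols; no ring is closed in this step. The step needs regioselectivity (secured by the substitution pattern), facial selectivity (secured by the aryl group on the carbon next to the one that takes boron) and chemoselectivity (benzyl ethers, arenes and the C2–O1 bonds are inert to borane and to cold alkaline peroxide).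

Step 13
Reactants: 22 tetradeca-O-benzyl ether of the target
Product: 23 fisetinidol-(4α→6)-fisetinidol-(4α→6)-[fisetinidol-(4α→8)]-catechin (CNP0263622.1)
Conditions: H2 (1 atm), Pd(OH)2/C, THF/MeOH/H2O, rt; filter under Ar, lyophilise
Reagents that add atoms: none
Why: Hydrogenolysis of all fourteen benzyl ethers under neutral conditions; the cyclic C2–O1 ethers and the diaryl-substituted C4 centres are not cleaved at ambient pressure, and no stereocentre is touched.

## Compound list

1 | 7-hydroxy-4H-chromen-4-one | O=c1ccoc2cc(O)ccc12 | starting material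
2 | 7-(benzyloxy)-4H-chromen-4-one | O=c1ccoc2cc(OCc3ccccc3)ccc12 | intermediate
3 | [3,4-bis(benzyloxy)phenyl]boronic acid | OB(O)c1ccc(OCc2ccccc2)c(OCc2ccccc2)c1 | starting material
4 | (2S)-7-(benzyloxy)-2-[3,4-bis(benzyloxy)phenyl]-2,3-dihydro-4H-chromen-4-one | O=C1C[C@@H](c2ccc(OCc3ccccc3)c(OCc3ccccc3)c2)Oc2cc(OCc3ccccc3)ccc12 | intermediate
5 | 1-(5-bromo-2,4-dihydroxyphenyl)ethan-1-one | CC(=O)c1cc(Br)c(O)cc1O | starting material
6 | 1-[4-(benzyloxy)-5-bromo-2-hydroxyphenyl]ethan-1-one | CC(=O)c1cc(Br)c(OCc2ccccc2)cc1O | intermediate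
7 | (2E)-1-[4-(benzyloxy)-5-bromo-2-hydroxyphenyl]-3-(dimethylamino)prop-2-en-1-one (enaminone, not isolated) | CN(C)/C=C/C(=O)c1cc(Br)c(OCc2ccccc2)cc1O | intermediate
8 | 7-(benzyloxy)-6-bromo-4H-chromen-4-one | O=c1ccoc2cc(OCc3ccccc3)c(Br)cc12 | intermediate
9 | (2S)-7-(benzyloxy)-2-[3,4-bis(benzyloxy)phenyl]-6-bromo-2,3-dihydro-4H-chromen-4-one | O=C1C[C@@H](c2ccc(OCc3ccccc3)c(OCc3ccccc3)c2)Oc2cc(OCc3ccccc3)c(Br)cc12 | intermediate
10 | (+)-catechin, (2R,3S)-2-(3,4-dihydroxyphenyl)chromane-3,5,7-triol | Oc1cc(O)c2c(c1)O[C@H](c1ccc(O)c(O)c1)[C@@H](O)C2 | starting material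
11 | 5,7,3',4'-tetra-O-benzyl-(+)-catechin (2R,3S) | c1ccccc1COc1cc(OCc3ccccc3)c2c(c1)O[C@H](c1ccc(OCc3ccccc3)c(OCc3ccccc3)c1)[C@@H](O)C2 | intermediate
12 | 3,5,7,3',4'-penta-O-benzyl-(+)-catechin (2R,3S) | c1ccccc1COc1cc(OCc3ccccc3)c2c(c1)O[C@H](c1ccc(OCc3ccccc3)c(OCc3ccccc3)c1)[C@@H](OCc1ccccc1)C2 | intermediate
13 | 8-bromo-3,5,7,3',4'-penta-O-benzyl-(+)-catechin (2R,3S) | c1ccccc1COc1cc(OCc3ccccc3)c2c(c1Br)O[C@H](c1ccc(OCc3ccccc3)c(OCc3ccccc3)c1)[C@@H](OCc1ccccc1)C2 | intermediate
14 | 8-bromo-6-iodo-3,5,7,3',4'-penta-O-benzyl-(+)-catechin (2R,3S) | c1ccccc1COc1c(I)c(OCc3ccccc3)c2c(c1Br)O[C@H](c1ccc(OCc3ccccc3)c(OCc3ccccc3)c1)[C@@H](OCc1ccccc1)C2 | intermediate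
15 | 8-bromo-6-lithio-3,5,7,3',4'-penta-O-benzyl-(+)-catechin (aryllithium, not isolated) | c1ccccc1COc1c([Li])c(OCc3ccccc3)c2c(c1Br)O[C@H](c1ccc(OCc3ccccc3)c(OCc3ccccc3)c1)[C@@H](OCc1ccccc1)C2 | intermediate
16 | tertiary carbinol: 14 with iodine replaced by the (2S)-7-(benzyloxy)-2-[3,4-bis(benzyloxy)phenyl]-6-bromo-4-hydroxychroman-4-yl group, mixture of C4 epimers (not isolated) | c1ccccc1COc1c(C3(O)C[C@@H](c4ccc(OCc5ccccc5)c(OCc5ccccc5)c4)Oc4cc(OCc5ccccc5)c(Br)cc34)c(OCc3ccccc3)c2c(c1Br)O[C@H](c1ccc(OCc3ccccc3)c(OCc3ccccc3)c1)[C@@H](OCc1ccccc1)C2 | intermediate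
17 | 8-bromo-6-[(2S)-7-(benzyloxy)-2-[3,4-bis(benzyloxy)phenyl]-6-bromo-2H-chromen-4-yl]-3,5,7,3',4'-penta-O-benzyl-(+)-catechin | c1ccccc1COc1c(C3=C[C@@H](c4ccc(OCc5ccccc5)c(OCc5ccccc5)c4)Oc4cc(OCc5ccccc5)c(Br)cc34)c(OCc3ccccc3)c2c(c1Br)O[C@H](c1ccc(OCc3ccccc3)c(OCc3ccccc3)c1)[C@@H](OCc1ccccc1)C2 | intermediate
18 | dilithio species: 17 with both Br replaced by Li (not isolated) | c1ccccc1COc1c(C3=C[C@@H](c4ccc(OCc5ccccc5)c(OCc5ccccc5)c4)Oc4cc(OCc5ccccc5)c([Li])cc34)c(OCc3ccccc3)c2c(c1[Li])O[C@H](c1ccc(OCc3ccccc3)c(OCc3ccccc3)c1)[C@@H](OCc1ccccc1)C2 | intermediate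
19 | bis-carbinol: 17 with each Br replaced by a (2S)-7-(benzyloxy)-2-[3,4-bis(benzyloxy)phenyl]-4-hydroxychroman-4-yl group, mixture at both C4 carbinol centres (not isolated) | c1ccccc1COc1c(C3=C[C@@H](c4ccc(OCc5ccccc5)c(OCc5ccccc5)c4)Oc4cc(OCc5ccccc5)c(C5(O)C[C@@H](c6ccc(OCc7ccccc7)c(OCc7ccccc7)c6)Oc6cc(OCc7ccccc7)ccc56)cc34)c(OCc3ccccc3)c2c(c1C1(O)C[C@@H](c3ccc(OCc4ccccc4)c(OCc4ccccc4)c3)Oc3cc(OCc4ccccc4)ccc13)O[C@H](c1ccc(OCc3ccccc3)c(OCc3ccccc3)c1)[C@@H](OCc1ccccc1)C2 | intermediate
20 | tris-flav-3-ene: penta-O-benzylcatechin (2R,3S) carrying at C8 a (2S)-7,3',4'-tris(benzyloxy)flav-3-en-4-yl group and at C6 a (2S)-7,3',4'-tris(benzyloxy)flav-3-en-4-yl group whose own C6 carries a third such (2S)-flav-3-en-4-yl group | c1ccccc1COc1c(C3=C[C@@H](c4ccc(OCc5ccccc5)c(OCc5ccccc5)c4)Oc4cc(OCc5ccccc5)c(C5=C[C@@H](c6ccc(OCc7ccccc7)c(OCc7ccccc7)c6)Oc6cc(OCc7ccccc7)ccc56)cc34)c(OCc3ccccc3)c2c(c1C1=C[C@@H](c3ccc(OCc4ccccc4)c(OCc4ccccc4)c3)Oc3cc(OCc4ccccc4)ccc13)O[C@H](c1ccc(OCc3ccccc3)c(OCc3ccccc3)c1)[C@@H](OCc1ccccc1)C2 | intermediate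
21 | tris(3-boryl) adduct, drawn as the three C3–BH2 groups; configuration at every carbon as in 22 (not isolated) | c1ccccc1COc1ccc2c(c1)O[C@H](c1ccc(OCc3ccccc3)c(OCc3ccccc3)c1)[C@@H](B)[C@@H]2c1cc2c(cc1OCc1ccccc1)O[C@H](c1ccc(OCc3ccccc3)c(OCc3ccccc3)c1)[C@@H](B)[C@@H]2c1c(OCc3ccccc3)c2c(c([C@@H]3c4ccc(OCc5ccccc5)cc4O[C@H](c4ccc(OCc5ccccc5)c(OCc5ccccc5)c4)[C@H]3B)c1OCc1ccccc1)O[C@H](c1ccc(OCc3ccccc3)c(OCc3ccccc3)c1)[C@@H](OCc1ccccc1)C2 | intermediate
22 | tetradeca-O-benzyl ether of the target: all phenols and O3 of unit 3 benzylated, 3-OH of units 1, 2 and 4 free; units 1, 2 and 4 each 2,3-trans-3,4-trans (2R,3S,4S as benzyl ethers), unit 3 (2R,3S) | c1ccccc1COc1ccc2c(c1)O[C@H](c1ccc(OCc3ccccc3)c(OCc3ccccc3)c1)[C@@H](O)[C@@H]2c1cc2c(cc1OCc1ccccc1)O[C@H](c1ccc(OCc3ccccc3)c(OCc3ccccc3)c1)[C@@H](O)[C@@H]2c1c(OCc3ccccc3)c2c(c([C@@H]3c4ccc(OCc5ccccc5)cc4O[C@H](c4ccc(OCc5ccccc5)c(OCc5ccccc5)c4)[C@H]3O)c1OCc1ccccc1)O[C@H](c1ccc(OCc3ccccc3)c(OCc3ccccc3)c1)[C@@H](OCc1ccccc1)C2 | intermediate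
23 | fisetinidol-(4α→6)-fisetinidol-(4α→6)-[fisetinidol-(4α→8)]-catechin; unit 1 (2R,3S,4R), units 2 and 4 (2R,3S,4S), unit 3 (2R,3S) | Oc1ccc2c(c1)O[C@H](c1ccc(O)c(O)c1)[C@@H](O)[C@@H]2c1cc2c(cc1O)O[C@H](c1ccc(O)c(O)c1)[C@@H](O)[C@@H]2c1c(O)c2c(c([C@@H]3c4ccc(O)cc4O[C@H](c4ccc(O)c(O)c4)[C@H]3O)c1O)O[C@H](c1ccc(O)c(O)c1)[C@@H](O)C2 | target

## Step count and weak points

Total: 13 steps. Longest linear sequence: 8 steps (10 to 23, steps 6 to 13); the flavanone branches (steps 1–2 and 3–5) join at steps 10 and 11.

Least certain steps: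

Step 12 (key step). Two things are most likely to go wrong. The first is slow or incomplete hydroboration at the two double bonds that carry the 2,6-dioxygenated ring of unit 3 at C4. The second is erosion of face selectivity at one of the three rings, which would give diastereomers differing in a single remote triad; forcing the reaction could also trigger β-elimination of the C3 borane with O1 (opening of ring C). The fallback sets out from 20 and replaces syn hydroboration by syn dihydroxylation followed by internal hydride delivery. OsO4 (catalytic, with N-methylmorpholine N-oxide and the matched cinchona ligand) should add anti to each C2 aryl to give the tris(3,4-cis-diol) F1. Silylation of the three secondary alcohols with i-Pr2SiHCl/imidazole would give the tris(3-O-diisopropylsilyl ether) F2. BF3·OEt2 at −78 °C should then ionise each tertiary, doubly benzylic C4–OH, and the Si–H tethered to O3 should reduce the cation on the O3 face through a five-membered array (H4 cis to O3, aryl trans). Fluoride work-up (Bu4NF) returns to the route at 22.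

Step 10. The hindered, basic aryl-metal may enolise flavanone 9 instead of adding; the enolate opens ring C by retro-oxa-Michael reaction, which costs material and the C2 configuration. Lithium–bromine scrambling with the aryl bromide of 9 is possible, and during dehydration acid could cause hydride transfer between flavenes or ionise the allylic C2–O1 bond. The fallback sets out from 9 and 14 and makes the same bond by cross-coupling. Tf2O with 2,6-di-tert-butyl-4-methylpyridine (no enolate is formed) converts 9 into the enol triflate F3. Aryllithium 15, made from 14 as before, is transmetalated with ZnCl2 to the arylzinc chloride F4. Negishi coupling (Pd(PPh3)4, THF), in which the alkenyl triflate should react before the electron-rich aryl bromides, gives 17 directly, without carbinol or acid.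

Step 11. The double exchange may be incomplete, or one aryllithium may be protonated, leaving mono-adducts that are hard to separate; the enolisation and acid risks of step 10 apply twice. The fallback sets out from 4 and 17 and separates metalation from C–C bond formation. Ketone 4 gives the enol triflate F5 (Tf2O, 2,6-di-tert-butyl-4-methylpyridine). Dilithio species 18, made from 17 as before, is quenched with 2-isopropoxy-4,4,5,5-tetramethyl-1,3,2-dioxaborolane to the isolable bis(pinacol boronate) F6. A double Suzuki–Miyaura coupling of F6 with F5 (Pd(OAc)2/SPhos, K3PO4, toluene/H2O) returns to the route at 20.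

Step 2 (and step 5, same reaction). Enantioselectivity may fall short with the electron-rich chromone and boronic acid, because insertion is slow and protodeboronation and ligand-free background addition compete. The fallback sets out from 2 and 3 and changes from asymmetric catalysis to kinetic resolution. The same addition with the achiral ligand 2,2'-bipyridine gives the racemic flavanone F7. Asymmetric transfer hydrogenation (RuCl(p-cymene)[(R,R)-TsDPEN] or its antipode, HCO2H/Et3N) should reduce the 2R ketone to the cis-flavan-4-ol F8, which is removed by chromatography. The unreacted 2S ketone is compound 4, at the cost of half the material; the same sequence from 8 and 3 would supply 9.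

## Further compounds

F1 | step 12 | tris(3,4-cis-diol): 22 with an additional β-OH at C4 of units 1, 2 and 4 | c1ccccc1COc1ccc2c(c1)O[C@H](c1ccc(OCc3ccccc3)c(OCc3ccccc3)c1)[C@@H](O)[C@]2(O)c1cc2c(cc1OCc1ccccc1)O[C@H](c1ccc(OCc3ccccc3)c(OCc3ccccc3)c1)[C@@H](O)[C@]2(O)c1c(OCc3ccccc3)c2c(c([C@]3(O)c4ccc(OCc5ccccc5)cc4O[C@H](c4ccc(OCc5ccccc5)c(OCc5ccccc5)c4)[C@H]3O)c1OCc1ccccc1)O[C@H](c1ccc(OCc3ccccc3)c(OCc3ccccc3)c1)[C@@H](OCc1ccccc1)C2
F2 | step 12 | tris(3-O-diisopropylsilyl ether) of F1 | c1ccccc1COc1ccc2c(c1)O[C@H](c1ccc(OCc3ccccc3)c(OCc3ccccc3)c1)[C@@H](O[SiH](C(C)C)C(C)C)[C@]2(O)c1cc2c(cc1OCc1ccccc1)O[C@H](c1ccc(OCc3ccccc3)c(OCc3ccccc3)c1)[C@@H](O[SiH](C(C)C)C(C)C)[C@]2(O)c1c(OCc3ccccc3)c2c(c([C@]3(O)c4ccc(OCc5ccccc5)cc4O[C@H](c4ccc(OCc5ccccc5)c(OCc5ccccc5)c4)[C@H]3O[SiH](C(C)C)C(C)C)c1OCc1ccccc1)O[C@H](c1ccc(OCc3ccccc3)c(OCc3ccccc3)c1)[C@@H](OCc1ccccc1)C2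
F3 | step 10 | (2S)-7-(benzyloxy)-2-[3,4-bis(benzyloxy)phenyl]-6-bromo-2H-chromen-4-yl trifluoromethanesulfonate | FC(F)(F)S(=O)(=O)OC1=C[C@@H](c2ccc(OCc3ccccc3)c(OCc3ccccc3)c2)Oc2cc(OCc3ccccc3)c(Br)cc12
F4 | step 10 | arylzinc chloride: 15 with Li replaced by ZnCl | c1ccccc1COc1c([Zn]Cl)c(OCc3ccccc3)c2c(c1Br)O[C@H](c1ccc(OCc3ccccc3)c(OCc3ccccc3)c1)[C@@H](OCc1ccccc1)C2
F5 | step 11 | (2S)-7-(benzyloxy)-2-[3,4-bis(benzyloxy)phenyl]-2H-chromen-4-yl trifluoromethanesulfonate | FC(F)(F)S(=O)(=O)OC1=C[C@@H](c2ccc(OCc3ccccc3)c(OCc3ccccc3)c2)Oc2cc(OCc3ccccc3)ccc12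
F6 | step 11 | bis(pinacol boronate): 17 with both Br replaced by 4,4,5,5-tetramethyl-1,3,2-dioxaborolan-2-yl | c1ccccc1COc1c(C3=C[C@@H](c4ccc(OCc5ccccc5)c(OCc5ccccc5)c4)Oc4cc(OCc5ccccc5)c(B5OC(C)(C)C(C)(C)O5)cc34)c(OCc3ccccc3)c2c(c1B1OC(C)(C)C(C)(C)O1)O[C@H](c1ccc(OCc3ccccc3)c(OCc3ccccc3)c1)[C@@H](OCc1ccccc1)C2
F7 | step 2 | racemic 7-(benzyloxy)-2-[3,4-bis(benzyloxy)phenyl]-2,3-dihydro-4H-chromen-4-one | O=C1CC(c2ccc(OCc3ccccc3)c(OCc3ccccc3)c2)Oc2cc(OCc3ccccc3)ccc12
F8 | step 2 | (2R,4R)-7-(benzyloxy)-2-[3,4-bis(benzyloxy)phenyl]chroman-4-ol (cis, from the unwanted enantiomer) | c1ccccc1COc1ccc2c(c1)O[C@@H](c1ccc(OCc3ccccc3)c(OCc3ccccc3)c1)C[C@H]2O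
A1 | alternative 1 | tri-O-benzylmollisacacidin, (2R,3S,4R)-7-(benzyloxy)-2-[3,4-bis(benzyloxy)phenyl]chromane-3,4-diol | c1ccccc1COc1ccc2c(c1)O[C@H](c1ccc(OCc3ccccc3)c(OCc3ccccc3)c1)[C@@H](O)[C@@H]2O
A2 | alternative 2 | (2R,3R)-7-(benzyloxy)-2-[3,4-bis(benzyloxy)phenyl]-3-[(tert-butyldimethylsilyl)oxy]-2,3-dihydro-4H-chromen-4-one | c1ccccc1COc1ccc2c(c1)O[C@H](c1ccc(OCc3ccccc3)c(OCc3ccccc3)c1)[C@@H](O[Si](C)(C)C(C)(C)C)C2=O
A3 | alternative 2 | tertiary carbinol from 8-lithio-penta-O-benzylcatechin and A2 (C4 unassigned) | c1ccccc1COc1cc(OCc3ccccc3)c2c(c1C1(O)[C@H](O[Si](C)(C)C(C)(C)C)[C@@H](c3ccc(OCc4ccccc4)c(OCc4ccccc4)c3)Oc3cc(OCc4ccccc4)ccc13)O[C@H](c1ccc(OCc3ccccc3)c(OCc3ccccc3)c1)[C@@H](OCc1ccccc1)C2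
A4 | alternative 3 | [4-(benzyloxy)-2-hydroxyphenyl](penta-O-benzylcatechin-8-yl)methanol (carbinol centre unassigned) | c1ccccc1COc1cc(OCc3ccccc3)c2c(c1C(O)c1ccc(OCc3ccccc3)cc1O)O[C@H](c1ccc(OCc3ccccc3)c(OCc3ccccc3)c1)[C@@H](OCc1ccccc1)C2
A5 | alternative 3 | ortho-quinone methide from A4 (alkene geometry unassigned) | c1ccccc1COc1cc(OCc3ccccc3)c2c(c1C=C1C=CC(OCc3ccccc3)=CC1=O)O[C@H](c1ccc(OCc3ccccc3)c(OCc3ccccc3)c1)[C@@H](OCc1ccccc1)C2
A6 | alternative 3 | 2-[(E)-2-[3,4-bis(benzyloxy)phenyl]ethenyl]-4,4,5,5-tetramethyl-1,3,2-dioxaborolane | CC1(C)OB(/C=C/c2ccc(OCc3ccccc3)c(OCc3ccccc3)c2)OC1(C)C
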